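Cedar had 0.190 M of second end groups in excess and larch 0.00500 M, yet both read 50% links at 3.00 min. The next run has to choose between east and north, two very different charges, and that reading suggests the excess may buy nothing.

| setting | ash | birch | cedar | larch | east | north |
|---|---|---|---|---|---|---|
| first end groups | 0.50 M | 0.50 M | 0.50 M | 0.52 M | 0.50 M | 0.30 M |
| second end groups | 0.66 M | 0.62 M | 0.69 M | 0.525 M | 0.525 M | 0.800 M |
| remark | run made earlier | run made earlier | run made earlier | run made earlier |  |  |
| time |  |  |  |  | 6.0 min | 6.0 min |

| run | time / min | links / % | first end groups / % |
|---|---|---|---|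
| ash | 0.250 | 96 | 0 |
| ash | 0.833 | 79 | 0 |
| ash | 1.33 | 68 | 0 |
| ash | 2.00 | 59 | 2 |
| ash | 3.00 | 56 | 5 |
| birch | 0.667 | 85 | 0 |
| birch | 1.33 | 68 | 0 |
| birch | 2.00 | 60 | 2 |
| birch | 2.50 | 55 | 0 |
| birch | 3.00 | 48 | 1 |
| cedar | 0.667 | 82 | 1 |
| cedar | 1.33 | 70 | 0 |
| cedar | 2.00 | 59 | 1 |
| cedar | 2.50 | 54 | 1 |
| cedar | 3.00 | 50 | 0 |
| larch | 0.250 | 92 | 7 |
| larch | 0.833 | 79 | 4 |
| larch | 1.33 | 70 | 2 |
| larch | 2.00 | 59 | 0 |
| larch | 3.00 | 50 | 0 |

(each reading ± 2 percentage points)



- which one finishes higher in amount of links, in percent of the first end groups charged ("neither" within 2 percentage points) (east / north / neither)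
- amount of links at the end, in percent of the first end groups charged, east
- amount of links at the end, in percent of the first end groups charged, north

First end groups are the limiting reagent in larch, 0.52 M against 0.525 M, and read 0% at 2.00 min. From that reading on we take links in larch as no longer fed, and what we watch is their fall. We treat that fall as a lag settling to a level that need not be zero. Averaging birch and cedar gives links of 83.5%, 69.0% and 59.5% at equal steps of 0.670 min. If each fall is a fixed fraction of the one before, as in a lag, we reckon:

shrink per step = 9.5 percentage points / 14 points = 0.655

settling time = step / ln(1/shrink) = 1.58 min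

floor = 83.5% − 14 points / (1 − shrink) = 41.4%

This floor, the share of the charge still standing as links once the fall has settled, lies below an even split, which is a fraction of 0.5. We take that even split as the zero of our scale for a two-way exchange. The floor is a rough reading: readings scatter by 2 points and the two falls differ by 5 points.

links at 6.0 min = floor + (59.5% − floor) × exp(−4.00 min / settling time) = 42.9%

We expect this figure from both east and north, so we would charge east and leave north's excess out. The weak point is north's 0.30 M of first end groups, a charge no earlier run tried.

The forecast names north, with east at 33% (28% to 38%) and north at 45% (34% to 52%), reasoning that “the links seem to react with each other”. Our reckoning differs, with one figure for both flasks.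

The outcome is neither: east gives 41.1% links and north 41.1%, and our 42.9% stood 1.8 points above them.

    links → over-reaction product (k = 2.90 × 10⁻⁶ /s)
    first end groups + second end groups → links + by-product (k = 2.00 /M/s)
    second end groups → decomposed reagent (k = 0.00290 /s)
    links ⇌ isomer of the product (K = 1.60, k = 0.00540 /s)

In north, links and isomer of the product exchange with a relaxation half-life of 1.32 min, short against 6.0 min. Our floor of 41.4% and settling time of 1.58 min put north read at 4.0 min at 46.6%, and that neighbour flask stands at 46.0% links.

(The readings were computed for substances that don't exist; scatter was added.)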